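**Retrosynthetic overview**

- Numbering: C1 is the lactone carbonyl carbon, C2–C32 are the 31 ring methylenes, and O33 is the ring oxygen joining C32 to C1.
- Feature: the only ring, the 33-membered lactone, is an unbranched loop of CH2 groups with no substituent and no stereocentre, so a remote CH2–CH2 bond, C22–C23, can be carried as an alkene.
- Target 10 ⇐ hydrogenation of the C22=C23 macrolactone 9 ⇐ ring-closing metathesis of diene ester 8 (the single ring-forming event).
- 8 ⇐ esterification (O33–C1) of tricos-22-enoic acid 6 with undec-10-en-1-ol 7; 6 ⇐ copper-catalysed C12–C13 coupling of undec-10-enylmagnesium bromide 2 (from bromide 1) with 12-bromododecanoic acid 3.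

Key step: step 4

Remark: the ring closure is expected to give 9 as an E/Z mixture; the E isomer is drawn, and both isomers converge on 10 in step 5. The oxacyclo name of 9 counts from the ring oxygen, so C22=C23 appears there as the 23-ene.

**Route**

Step 1
Reactants: 1 11-bromoundec-1-ene
Product: 2 undec-10-enylmagnesium bromide
Conditions: Mg turnings (1.3 equiv), I2 (cat.), THF, slow addition of 1 at 35–40 °C; kept under Ar as a titrated THF solution
Reagents that add atoms: magnesium, [Mg]
Why: Grignard reagent formation by insertion of magnesium into an unhindered primary C–Br bond is routine, the remote terminal alkene is inert to it, and slow addition at moderate dilution should keep Wurtz homocoupling low.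

Step 2
Reactants: 2 undec-10-enylmagnesium bromide, 3 12-bromododecanoic acid
Product: 6 tricos-22-enoic acid, via chloromagnesium 12-bromododecanoate 4 (not isolated), via chloromagnesium tricos-22-enoate 5 (not isolated)
Conditions: 3, MeMgCl (1.0 equiv), THF, −20 °C; then Li2CuCl4 (3 mol%), 2 (1.3 equiv), −20 °C to rt; aq. HCl work-up; recrystallization (acetone)
Reagents that add atoms: none
Why: Li2CuCl4-catalysed cross-coupling of a primary alkyl Grignard reagent with a primary alkyl bromide: pre-forming the chloromagnesium carboxylate 4 removes the acidic proton, the carboxylate is inert to the Grignard reagent at this temperature, and the alkylcopper species generated from 2 displaces the unhindered C12 bromide to make the C12–C13 bond while the terminal alkene stays untouched.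

Step 3
Reactants: 6 tricos-22-enoic acid, 7 undec-10-en-1-ol
Product: 8 undec-10-en-1-yl tricos-22-enoate
Conditions: DCC (1.1 equiv), DMAP (10 mol%), CH2Cl2, 0 °C to rt
Reagents that add atoms: none
Why: Steglich esterification: carbodiimide activation of the acid with DMAP as acyl-transfer catalyst should acylate the unhindered primary alcohol under neutral conditions that leave both terminal alkenes untouched.

Step 4
Reactants: 8 undec-10-en-1-yl tricos-22-enoate
Product: 9 (E)-oxacyclotritriacont-23-en-2-one
Conditions: second-generation Grubbs catalyst (H2IMes)(PCy3)Cl2Ru=CHPh (5 mol%), 1,4-benzoquinone (10 mol%), CH2Cl2 (2 mM final, syringe-pump addition of 8 over 8 h), 40 °C, Ar sparge; then ethyl vinyl ether, silica filtration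
Reagents that add atoms: none
Why: Ring-closing olefin metathesis by the metallacyclobutane mechanism: after phosphine loss the ruthenium benzylidene exchanges onto one terminal alkene of 8, the resulting alkylidene adds across the second terminal alkene in an intramolecular [2+2] step, and cycloreversion of the ruthenacyclobutane forms the C22=C23 double bond while the ruthenium methylidene carries the chain and ethylene escapes. The closest known reaction type is the macrocyclic ring-closing metathesis of ester-tethered α,ω-dienes to unsaturated macrolides. The single 33-membered ring closes end to end at the alkene–alkene junction between C22 of the acid chain and C23 (C10 of the alcohol chain), a strain-free large-ring closure that costs only the entropy of bringing the chain ends together. No stereocentre is formed, and the E/Z ratio of the new alkene needs no control because step 5 removes it. The selectivity needed is ring closure over intermolecular acyclic diene metathesis, which the 2 mM concentration, the slow addition and the reversibility of metathesis should secure, since at this dilution oligomers are returned to the cyclic monomer while the argon sparge removes ethylene. Positional fidelity of the alkenes, needed so that no ring-contracted homologue forms, is protected by the benzoquinone hydride scavenger and the low temperature, and the alkenes sit 20 and 9 methylenes from the ester, too far for carbonyl chelation to sequester the ruthenium carbene.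

Step 5
Reactants: 9 (E)-oxacyclotritriacont-23-en-2-one
Product: 10 oxacyclotritriacontan-2-one
Conditions: H2 (1 atm), 10% Pd/C, EtOAc, rt
Reagents that add atoms: none
Why: Heterogeneous catalytic hydrogenation saturates the isolated 1,2-disubstituted C22=C23 alkene of either geometry, and the lactone, which has no allylic or benzylic C–O bond, is inert under these conditions; no stereocentre arises.

**Compound list**

1 | 11-bromoundec-1-ene | C=CCCCCCCCCCBr | starting material
2 | undec-10-enylmagnesium bromide | C=CCCCCCCCCC[Mg]Br | intermediate
3 | 12-bromododecanoic acid | OC(=O)CCCCCCCCCCCBr | starting material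
4 | chloromagnesium 12-bromododecanoate | BrCCCCCCCCCCCC(=O)O[Mg]Cl | intermediate
5 | chloromagnesium tricos-22-enoate | C=CCCCCCCCCCCCCCCCCCCCCC(=O)O[Mg]Cl | intermediate
6 | tricos-22-enoic acid | C=CCCCCCCCCCCCCCCCCCCCCC(=O)O | intermediate
7 | undec-10-en-1-ol | C=CCCCCCCCCCO | starting material
8 | undec-10-en-1-yl tricos-22-enoate | C=CCCCCCCCCCCCCCCCCCCCCC(=O)OCCCCCCCCCC=C | intermediate
9 | (E)-oxacyclotritriacont-23-en-2-one (E/Z mixture expected, E drawn) | O=C1CCCCCCCCCCCCCCCCCCCC/C=C/CCCCCCCCCO1 | intermediate
10 | oxacyclotritriacontan-2-one (32-dotriacontanolide) | O=C1CCCCCCCCCCCCCCCCCCCCCCCCCCCCCCCO1 | target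

**Step count**

Total steps: 5. Longest linear sequence: 5 steps (1 → 2 → 6 → 8 → 9 → 10).

**Steps most likely to fail**

1. Step 4 (ring-closing metathesis). Intermolecular metathesis may outrun ring closure, so that linear and cyclic oligomers build up. Ruthenium-hydride-mediated double-bond migration before closure would also excise a CH2 unit and give ring-contracted homologues. Fallback: set out from 6 and 7, make the same C22=C23 bond intermolecularly and close the ring at the ester instead. Cross-metathesis of 6 with excess 7 (4 equiv) under second-generation Grubbs catalyst (H2IMes)(PCy3)Cl2Ru=CHPh in CH2Cl2 at 40 °C should give (E)-32-hydroxydotriacont-22-enoic acid F1 as an E/Z mixture, separable by chromatography from the diol and diacid homodimers. Hydrogenation (H2, 10% Pd/C, THF, 40 °C) should give 32-hydroxydotriacontanoic acid F2. Yamaguchi macrolactonization then follows: 2,4,6-trichlorobenzoyl chloride and Et3N in THF form 32-hydroxydotriacontanoic 2,4,6-trichlorobenzoic anhydride F3, which is added slowly to DMAP in refluxing toluene at high dilution. The route is rejoined at 10.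

2. Step 2 (copper-catalysed coupling). Wurtz-type homocoupling and protonation of the Grignard reagent may compete, and substitution at the sparingly soluble magnesium carboxylate may be slow, leaving bromo acid that is hard to remove from the product. Fallback: set out from 1 and 3 and switch to an ester-tolerant organozinc coupling. Fischer esterification of 3 (MeOH, cat. H2SO4, reflux) should give methyl 12-bromododecanoate F4. Zinc insertion into 1 (Zn dust, LiCl, THF, 50 °C) should give undec-10-enylzinc bromide F5. Negishi alkyl–alkyl cross-coupling of F4 with F5 (Pd2(dba)3, tricyclopentylphosphine, N-methylimidazole, THF/NMP, 80 °C) should give methyl tricos-22-enoate F6. Saponification (LiOH, THF/MeOH/H2O, then aq. HCl) rejoins the route at 6.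

3. Step 3 (esterification). The carbodiimide-activated acid may rearrange to an unreactive N-acylurea, and the urea may be carried along with the waxy ester. Fallback: set out from 6 and 1 and form the ester by carboxylate O-alkylation instead of acyl activation. Treating 6 with Cs2CO3 in DMF at 50 °C and 11-bromoundec-1-ene 1 should give the ester by SN2 displacement at the primary bromide, rejoining the route at 8. No new compound is made.

**Further compounds**

F1 | step 4 | (E)-32-hydroxydotriacont-22-enoic acid | OC(=O)CCCCCCCCCCCCCCCCCCCC/C=C/CCCCCCCCCO
F2 | step 4 | 32-hydroxydotriacontanoic acid | OC(=O)CCCCCCCCCCCCCCCCCCCCCCCCCCCCCCCO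
F3 | step 4 | 32-hydroxydotriacontanoic 2,4,6-trichlorobenzoic anhydride | OCCCCCCCCCCCCCCCCCCCCCCCCCCCCCCCC(=O)OC(=O)c1c(Cl)cc(Cl)cc1Cl
F4 | step 2 | methyl 12-bromododecanoate | COC(=O)CCCCCCCCCCCBr
F5 | step 2 | undec-10-enylzinc bromide | C=CCCCCCCCCC[Zn]Br
F6 | step 2 | methyl tricos-22-enoate | C=CCCCCCCCCCCCCCCCCCCCCC(=O)OC
F0 | step 3 | none | none
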